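**Strategy.** The dihydropyranone C ring (O1, C2, C3, C4, C4a, C8a) is cut at C2. Without the ArCH carbon C2, O1 closes on C3 to a five-membered 2-hydroxybenzofuran-3(2H)-one, the lactol of an o-hydroxyaryl glyoxal. Its lactol carbon and OH are the later C3 and 3-OH. The key step exploits the O1–C2(aryl)–C3(OH)–C4(=O) array of this ring: an enantiopure 4-benzyloxybenzyl sulfonium ylide epoxidises the ring-opened aldehyde, and O1 then opens the epoxide at the benzylic carbon. One operation joins the two halves, inserts C2 between O1 and C3 (five- to six-membered ring) and sets C2 and C3. The C6 diarylethane centre comes earlier from an asymmetric hydrogenation.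

Key step: step 8

Remark: flavonoid numbering (O1, C2 … C8a) is used for all intermediates.

Assumption: the (1S,4S,5S)-sulfide is taken to leave open the ylide face that makes the ylide carbon (S) in epoxide 17, the spatial analogue of (S,S)-stilbene oxide. If the sense proves opposite, the equally available enantiomeric sulfide is used in the same way.

Step 1
Reactants: 1 3,5-dimethoxyphenol
Product: 2 triisopropyl(3,5-dimethoxyphenoxy)silane
Conditions: TIPSCl, imidazole, DMF, rt
Reagents that add atoms: triisopropylsilyl chloride, CC(C)[Si](Cl)(C(C)C)C(C)C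
Why: Standard O-silylation of a phenol; the bulky, non-coordinating OTIPS group masks the later O1 and shields its two ortho positions, so that the metalation in step 2 goes between the two methoxy groups.

Step 2
Reactants: 2 triisopropyl(3,5-dimethoxyphenoxy)silane; 3 1-[4-(benzyloxy)phenyl]ethan-1-one
Product: 6 {4-[1-(4-benzyloxyphenyl)ethenyl]-3,5-dimethoxyphenoxy}triisopropylsilane, via aryllithium 4 (not isolated), via tertiary carbinol 5 (not isolated)
Conditions: n-BuLi, THF, 0 °C to rt; 3, −78 °C to rt; AcOH quench; crude, PPTS (cat.), toluene, 60 °C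
Reagents that add atoms: none
Why: Directed ortho-metalation at the carbon flanked by two coordinating OMe groups, 1,2-addition of the aryllithium to the ketone and E1 dehydration of the doubly benzylic carbinol (only the CH3 carries β-hydrogens) should give the 1,1-diarylethene.

Step 3
Reactants: 6 {4-[1-(4-benzyloxyphenyl)ethenyl]-3,5-dimethoxyphenoxy}triisopropylsilane
Product: 7 {4-[(1R)-1-(4-benzyloxyphenyl)ethyl]-3,5-dimethoxyphenoxy}triisopropylsilane
Conditions: H2 (5 bar), [Ir(cod)(L*)]BArF (1 mol %, L* = chiral phosphite–oxazoline), CH2Cl2, rt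
Reagents that add atoms: none
Why: Iridium–N,P-catalysed asymmetric hydrogenation of an unfunctionalised 1,1-diarylethene: the 2,6-dimethoxyaryl ring is forced perpendicular to the alkene while the 4-benzyloxyphenyl ring stays coplanar, so the catalyst can tell the two aryl groups apart, the ligand enantiomer is chosen to deliver H2 to the face that gives the (R) centre, and benzyl and silyl ethers are inert to this homogeneous catalyst.

Step 4
Reactants: 7 {4-[(1R)-1-(4-benzyloxyphenyl)ethyl]-3,5-dimethoxyphenoxy}triisopropylsilane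
Product: 8 4-[(1R)-1-(4-benzyloxyphenyl)ethyl]-3,5-dimethoxyphenol
Conditions: TBAF, AcOH, THF, 0 °C
Reagents that add atoms: none
Why: Fluoride-induced cleavage of the aryl silyl ether, buffered so that the electron-rich phenoxide is protonated at once; no other group responds to fluoride.

Step 5
Reactants: 8 4-[(1R)-1-(4-benzyloxyphenyl)ethyl]-3,5-dimethoxyphenol
Product: 9 1-{3-[(1R)-1-(4-benzyloxyphenyl)ethyl]-6-hydroxy-2,4-dimethoxyphenyl}ethan-1-one
Conditions: AcCl, SnCl4, CH2Cl2, −40 to −10 °C; aq. work-up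
Reagents that add atoms: acetyl chloride, CC(=O)Cl
Why: Friedel–Crafts acylation of a phloroglucinol-type ring whose only two free positions are equivalent (both ortho to OH), so no regioisomer can arise, and the low temperature protects the acid-sensitive aryl–CH(CH3)Ar bond, its stereocentre and the benzyl ether.

Step 6
Reactants: 9 1-{3-[(1R)-1-(4-benzyloxyphenyl)ethyl]-6-hydroxy-2,4-dimethoxyphenyl}ethan-1-one
Product: 11 5-[(1R)-1-(4-benzyloxyphenyl)ethyl]-2-hydroxy-4,6-dimethoxy-1-benzofuran-3(2H)-one, via open-chain glyoxal 10 (not isolated)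
Conditions: SeO2, 1,4-dioxane/H2O, 90 °C
Reagents that add atoms: selenium dioxide, O=[Se]=O
Why: Riley oxidation of the methyl ketone to the aryl glyoxal, whose aldehyde is captured by the only free ortho OH as the five-membered lactol; the new lactol centre forms as a mixture of epimers, which does not matter because it is opened again in step 8.

Step 7
Reactants: 12 (1S,4S,5S)-isothiocineole; 13 [4-(benzyloxy)phenyl]methanol
Product: 14 (1S,4S,5S,6S)-6-[4-(benzyloxy)benzyl]-4,7,7-trimethyl-6-thiabicyclo[3.2.1]octan-6-ium tetrafluoroborate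
Conditions: HBF4·OEt2, Et2O, 0 °C to rt
Reagents that add atoms: tetrafluoroboric acid, [H+].F[B-](F)(F)F
Why: SN1-type S-alkylation of the sulfide by the 4-benzyloxybenzyl cation released from the alcohol; attack through the less hindered exo lone pair should fix a single configuration at sulfur.

Step 8
Reactants: 11 5-[(1R)-1-(4-benzyloxyphenyl)ethyl]-2-hydroxy-4,6-dimethoxy-1-benzofuran-3(2H)-one; 14 sulfonium tetrafluoroborate
Product: 18 (2R,3R)-2-[4-(benzyloxy)phenyl]-6-[(1R)-1-(4-benzyloxyphenyl)ethyl]-3-hydroxy-5,7-dimethoxychroman-4-one, via sulfonium ylide 15 (not isolated), via potassium phenoxide glyoxal 16 (not isolated), via trans-epoxy ketone 17 (not isolated)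
Conditions: 14 (1.2 equiv), KHMDS (1.15 equiv), THF, −78 °C; 11 pre-treated with KHMDS (1.0 equiv), THF, −78 °C, added; −78 to −40 °C; then MsOH (1.3 equiv), HFIP, −40 to 0 °C
Reagents that add atoms: none
Why: KHMDS opens lactol 11 to the phenoxide glyoxal 16, whose aldehyde (the ketone is deactivated by the oxido- and methoxy-substituted ring) is attacked by the preformed ylide 15 to give an anti betaine that closes (3-exo-tet) to the trans-epoxy ketone 17 with loss of the sulfide, i.e. an asymmetric Corey–Chaykovsky epoxidation of a lactol-masked aldehyde. Acidification in HFIP then lets O1 open the epoxide at its benzylic carbon (6-endo-tet), so that the ArCH carbon ends up inserted into the former O1–C(lactol) bond and the five-membered ring becomes the six-membered one; the closest known reactions are the one-carbon ring expansions of cyclic hemiaminals and sugar lactols with sulfur ylides and the cyclisation of 2'-hydroxychalcone epoxides to dihydroflavonols. C2 is fixed by the ylide face that the bicyclic sulfide leaves open and is inverted once in the ring closure ((S) in 17, (R) in 18), while C3 follows from the anti (trans-epoxide) selectivity of betaine formation and keeps its C–O bond. If the opening takes on SN1 character, the retained C3 centre should still steer closure to the diequatorial 2,3-trans product. The step needs 6-endo over 5-exo opening (attack at the α-keto carbon would lead to aurone-type benzofuranones), and the cation-stabilising 4-benzyloxyphenyl group together with the switch from phenoxide to acid/HFIP activation before warming should secure it. The 5-O-methyl group leaves O1 as the only phenol, which secures the 6- rather than the 8-substituted ring system.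

Step 9
Reactants: 18 (2R,3R)-2-[4-(benzyloxy)phenyl]-6-[(1R)-1-(4-benzyloxyphenyl)ethyl]-3-hydroxy-5,7-dimethoxychroman-4-one
Product: 19 (2R,3R)-3,5-dihydroxy-2-(4-hydroxyphenyl)-6-[(1R)-1-(4-hydroxyphenyl)ethyl]-7-methoxychroman-4-one
Conditions: BCl3, pentamethylbenzene, CH2Cl2, −78 to 0 °C; MeOH, then aq. NaHCO3
Reagents that add atoms: none
Why: Boron trichloride ether cleavage: both aryl benzyl ethers fall with pentamethylbenzene as cation scavenger, the 5-OMe is cleaved through its chelate with C4=O, the unchelated 7-OMe stays, and no stereocentre is touched (2,3-trans is also the thermodynamic arrangement).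

**Compound list**

1 | 3,5-dimethoxyphenol | COc1cc(O)cc(OC)c1 | starting material
2 | triisopropyl(3,5-dimethoxyphenoxy)silane | COc1cc(O[Si](C(C)C)(C(C)C)C(C)C)cc(OC)c1 | intermediate
3 | 1-[4-(benzyloxy)phenyl]ethan-1-one | CC(=O)c1ccc(OCc2ccccc2)cc1 | starting material
4 | [2,6-dimethoxy-4-(triisopropylsilyloxy)phenyl]lithium | [Li]c1c(OC)cc(O[Si](C(C)C)(C(C)C)C(C)C)cc1OC | intermediate
5 | rac-1-[4-(benzyloxy)phenyl]-1-[2,6-dimethoxy-4-(triisopropylsilyloxy)phenyl]ethan-1-ol | COc1cc(O[Si](C(C)C)(C(C)C)C(C)C)cc(OC)c1C(C)(O)c1ccc(OCc2ccccc2)cc1 | intermediate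
6 | {4-[1-(4-benzyloxyphenyl)ethenyl]-3,5-dimethoxyphenoxy}triisopropylsilane | COc1cc(O[Si](C(C)C)(C(C)C)C(C)C)cc(OC)c1C(=C)c1ccc(OCc2ccccc2)cc1 | intermediate
7 | {4-[(1R)-1-(4-benzyloxyphenyl)ethyl]-3,5-dimethoxyphenoxy}triisopropylsilane | COc1cc(O[Si](C(C)C)(C(C)C)C(C)C)cc(OC)c1[C@H](C)c1ccc(OCc2ccccc2)cc1 | intermediate
8 | 4-[(1R)-1-(4-benzyloxyphenyl)ethyl]-3,5-dimethoxyphenol | COc1cc(O)cc(OC)c1[C@H](C)c1ccc(OCc2ccccc2)cc1 | intermediate
9 | 1-{3-[(1R)-1-(4-benzyloxyphenyl)ethyl]-6-hydroxy-2,4-dimethoxyphenyl}ethan-1-one | CC(=O)c1c(O)cc(OC)c([C@H](C)c2ccc(OCc3ccccc3)cc2)c1OC | intermediate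
10 | 2-{3-[(1R)-1-(4-benzyloxyphenyl)ethyl]-6-hydroxy-2,4-dimethoxyphenyl}-2-oxoacetaldehyde | O=CC(=O)c1c(O)cc(OC)c([C@H](C)c2ccc(OCc3ccccc3)cc2)c1OC | intermediate
11 | 5-[(1R)-1-(4-benzyloxyphenyl)ethyl]-2-hydroxy-4,6-dimethoxy-1-benzofuran-3(2H)-one (both C2 epimers) | COc1cc2OC(O)C(=O)c2c(OC)c1[C@H](C)c1ccc(OCc3ccccc3)cc1 | intermediate
12 | (1S,4S,5S)-4,7,7-trimethyl-6-thiabicyclo[3.2.1]octane (isothiocineole) | C[C@H]1CC[C@H]2C[C@@H]1SC2(C)C | starting material
13 | [4-(benzyloxy)phenyl]methanol | OCc1ccc(OCc2ccccc2)cc1 | starting material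
14 | (1S,4S,5S,6S)-6-[4-(benzyloxy)benzyl]-4,7,7-trimethyl-6-thiabicyclo[3.2.1]octan-6-ium tetrafluoroborate | C[C@H]1CC[C@H]2C[C@@H]1[S@+](Cc1ccc(OCc3ccccc3)cc1)C2(C)C.F[B-](F)(F)F | intermediate
15 | 4-benzyloxybenzylide of 14 (sulfonium ylide) | C[C@H]1CC[C@H]2C[C@@H]1[S@+]([CH-]c1ccc(OCc3ccccc3)cc1)C2(C)C | intermediate
16 | potassium 4-[(1R)-1-(4-benzyloxyphenyl)ethyl]-3,5-dimethoxy-2-(oxoacetyl)phenolate | [K+].[O-]c1cc(OC)c([C@H](C)c2ccc(OCc3ccccc3)cc2)c(OC)c1C(=O)C=O | intermediate
17 | {(2R,3S)-3-[4-(benzyloxy)phenyl]oxiran-2-yl}{3-[(1R)-1-(4-benzyloxyphenyl)ethyl]-6-hydroxy-2,4-dimethoxyphenyl}methanone | COc1cc(O)c(C(=O)[C@@H]2O[C@H]2c2ccc(OCc3ccccc3)cc2)c(OC)c1[C@H](C)c1ccc(OCc2ccccc2)cc1 | intermediate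
18 | (2R,3R)-2-[4-(benzyloxy)phenyl]-6-[(1R)-1-(4-benzyloxyphenyl)ethyl]-3-hydroxy-5,7-dimethoxychroman-4-one | COc1cc2c(c(OC)c1[C@H](C)c1ccc(OCc3ccccc3)cc1)C(=O)[C@H](O)[C@@H](c1ccc(OCc3ccccc3)cc1)O2 | intermediate
19 | (2R,3R)-3,5-dihydroxy-2-(4-hydroxyphenyl)-6-[(1R)-1-(4-hydroxyphenyl)ethyl]-7-methoxychroman-4-one | COc1cc2c(c(O)c1[C@H](C)c1ccc(O)cc1)C(=O)[C@H](O)[C@@H](c1ccc(O)cc1)O2 | target

Total step count: 9. Longest linear sequence: 8 (steps 1–6, 8, 9).

**Steps most likely to fail**

**1. Step 8.**
- What may go wrong: the phenoxide may attack the α-keto carbon of the epoxide (5-exo) before the acid switch, with later loss of water toward aurone-type material. The very reactive glyoxal aldehyde may also make syn-betaine formation irreversible and erode the trans selectivity.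
- Fallback, from 17 back to 18: the cold mixture is neutralised with MsOH alone. The crude epoxide 17 is opened at the benzylic carbon by an external soft nucleophile (BnSH, SnCl4, CH2Cl2, −20 °C) to the β-benzylsulfanyl α-hydroxy ketone F1, in which the C3 centre is untouched. Thiophilic activation (AgBF4, CH2Cl2, 0 °C) then lets O1 close the six-membered ring under control of C3 and gives 18.

**2. Step 3.**
- What may go wrong: poor enantioface discrimination or slow turnover on the alkene that carries a di-ortho-substituted aryl group.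
- Fallback, from 2 and 3 back to 8: this route is stereospecific instead of enantioselective.
  - 2 is lithiated as in step 2 and quenched with 2-isopropoxy-4,4,5,5-tetramethyl-1,3,2-dioxaborolane to the aryl pinacol boronate F2.
  - Ketone 3 is reduced by Ru–TsDPEN asymmetric transfer hydrogenation to (S)-1-[4-(benzyloxy)phenyl]ethanol F3 and carbamoylated (iPr2NCOCl, Et3N) to the (S)-diisopropylcarbamate F4.
  - s-BuLi (Et2O, −78 °C) lithiates F4 with retention and F2 adds with retention. The 1,2-metallate shift (MgBr2, MeOH, warming) displaces the carbamate with inversion to the tertiary boronic ester F5.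
  - TBAF·3H2O replaces boron by hydrogen with retention and removes the silyl group in the same pot, which gives 8.

**3. Step 9.**
- What may go wrong: incomplete cleavage of the hindered 5-O-methyl group at temperatures that the benzylic C2–O1 bond and the C6 aryl–CH bond tolerate, and C-benzylation of the electron-rich rings.
- Fallback, from 18 back to 19: the two deprotections are separated. Hydrogenolysis (H2, Pd(OH)2/C, EtOAc/MeOH) removes both benzyl groups and gives the 5-O-methyl ether of the target F6. A mild chelation-controlled demethylation (MgI2·OEt2, THF, 50 °C) then frees only the 5-OH and gives 19.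

**Further compounds**

F1 | step 8 | (2S)-3-(benzylsulfanyl)-3-[4-(benzyloxy)phenyl]-1-{3-[(1R)-1-(4-benzyloxyphenyl)ethyl]-6-hydroxy-2,4-dimethoxyphenyl}-2-hydroxypropan-1-one (both C3 epimers) | COc1cc(O)c(C(=O)[C@H](O)C(SCc2ccccc2)c2ccc(OCc3ccccc3)cc2)c(OC)c1[C@H](C)c1ccc(OCc2ccccc2)cc1
F2 | step 3 | 2-[2,6-dimethoxy-4-(triisopropylsilyloxy)phenyl]-4,4,5,5-tetramethyl-1,3,2-dioxaborolane | COc1cc(O[Si](C(C)C)(C(C)C)C(C)C)cc(OC)c1B1OC(C)(C)C(C)(C)O1
F3 | step 3 | (S)-1-[4-(benzyloxy)phenyl]ethanol | C[C@H](O)c1ccc(OCc2ccccc2)cc1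
F4 | step 3 | (S)-1-[4-(benzyloxy)phenyl]ethyl N,N-diisopropylcarbamate | C[C@H](OC(=O)N(C(C)C)C(C)C)c1ccc(OCc2ccccc2)cc1
F5 | step 3 | (R)-2-{1-[4-(benzyloxy)phenyl]-1-[2,6-dimethoxy-4-(triisopropylsilyloxy)phenyl]ethyl}-4,4,5,5-tetramethyl-1,3,2-dioxaborolane | COc1cc(O[Si](C(C)C)(C(C)C)C(C)C)cc(OC)c1[C@](B1OC(C)(C)C(C)(C)O1)(C)c1ccc(OCc2ccccc2)cc1
F6 | step 9 | (2R,3R)-3-hydroxy-2-(4-hydroxyphenyl)-6-[(1R)-1-(4-hydroxyphenyl)ethyl]-5,7-dimethoxychroman-4-one | COc1cc2c(c(OC)c1[C@H](C)c1ccc(O)cc1)C(=O)[C@H](O)[C@@H](c1ccc(O)cc1)O2
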